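Readings and results were computed on assumed constants.

Ask first where the flask must stop.

| flask | D | G | Z | remark | time |
|---|---|---|---|---|---|
| south-east | 0.23 M | 3.2 mM | 0.5 mol% | run made earlier |  |
| east | 0.23 M | 5.1 mM | 0.5 mol% | run made earlier |  |
| north-east | 0.46 M | 2.3 mM | 0.5 mol% | run made earlier |  |
| flask | 0.23 M | 2.30 mM | 0.5 mol% |  | 40 min |

| run | time / min | E / % | D / % |
|---|---|---|---|
| south-east | 3.00 | 24.6 | 75.6 |
| south-east | 8.00 | 24.9 | 75.4 |
| south-east | 15.0 | 24.7 | 75.1 |
| south-east | 40.0 | 25.0 | 75.1 |
| east | 5.00 | 14.9 | 84.6 |
| east | 15.0 | 15.8 | 85.2 |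
| east | 25.0 | 15.1 | 84.6 |
| east | 40.0 | 15.7 | 84.3 |
| north-east | 10.0 | 91.8 | 8.0 |
| north-east | 20.0 | 94.8 | 5.2 |
| north-east | 30.0 | 95.8 | 3.9 |
| north-east | 40.0 | 96.6 | 3.1 |

(each reading ± 0.3 percentage points)

- average number of monomer units in a chain (chains begun, living or dead) at 40 min
- part of the D that has reacted at 40 min

- the average divides the monomer in chains by the number of chains begun, living and dead together
- the earlier runs do not show the number of chains; that part of a forecast is a guess

I read the runs one at a time. In the south-east run D stood level at 75.3% from 3.00 min on, so growth had ended. I supposed that each Z begins one living end, 1.15 mM of them here, and that each G kills one. The same living ends then consume D and G, so the logarithm of D's fall keeps a fixed ratio to the logarithm of G's fall. I called this the growth-per-kill ratio, a selectivity factor between growth and killing. With G falling by the number of ends, the south-east run gave 0.637.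

The east run held more G than the south-east run, its D levelled higher, at 84.7%, and the ratio came to 0.651. In the north-east run G matched the ends, and D was still falling, from 8.0% at 10.0 min to 3.1% at 40.0 min.

I carried the mean, 0.644, as the growth-per-kill ratio. In the asked flask the ends take half of the G, so I reckoned 36.0% of the D reacted. The earlier runs show no chain count, so one chain per Z was a guess, and it gave a length of 72.0. The forecast also gave 36% and 72, “assuming every Z starts one chain”.

The flask gave 35.7% reacted and an average chain of 71.3. At 4.00 min its Z stood at 0.0949% of the charge with 35.6% of the D reacted, and at 400 min the part of the D reacted was 35.7%.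

    D + J → X + E (k = 1.10 M⁻¹ s⁻¹)
    D + X → E + X, rate k2*[X]*[D] (k = 27.0 M⁻¹ s⁻¹)
    X + G → L (k = 43.0 M⁻¹ s⁻¹)
    Z → J (k = 0.0290 s⁻¹)

G ended at 50.0% of its charge in this flask, which with the ratio 0.644 puts D at 64.0%, and D stood at 64.3%. For a neighbour flask charged with 0.0039 M of G, its other charges and the time as in the asked flask, the same ratio put D at 79.9%, and the D of that flask ended at 79.9%.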